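The route cuts the C(sp3)–C(sp2) bond between the second CH2 of the chain on the quaternary ring-A carbon (C1 of the octalin) and the vinylic CH of the (E)-trisubstituted olefin. One operation, hydroboration followed by B-alkyl Suzuki–Miyaura coupling, joins the bicyclic core to the whole side chain. A vinyl group on that quaternary carbon becomes the nucleophilic CH2CH2–B unit. An (E)-alkenyl iodide, made by carboalumination and carrying the protected diol, supplies the olefin with its geometry fixed. The step exploits the fact that the quaternary carbon of ring A bears exactly a two-carbon spacer to that olefin, so a 1-vinyl octalin and a terminal alkyne are the true precursors.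

Key step: step 13

Remark: the target is drawn as the free bis(hydrogen sulfate); the last step gives it as a salt, and brief contact with an acidic ion-exchange resin is assumed to give the drawn form.

Step 1
Reactants: 1 2-methylcyclohex-2-en-1-one; 2 2-(bromomethyl)-1,4-dimethoxybenzene
Product: 4 (2R,3S)-2-[(2,5-dimethoxyphenyl)methyl]-2,3-dimethylcyclohexan-1-one, via dimethylaluminium enolate 3 (not isolated)
Conditions: Me3Al, Cu(O2CC4H3S) (copper thiophene-2-carboxylate, 2 mol%), (S,R,R)-phosphoramidite ligand from (S)-BINOL and bis[(R)-1-phenylethyl]amine (4 mol%), Et2O, −30 °C; then MeLi, THF/DMPU, −30 °C; then 2, −30 °C → rt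
Reagents that add atoms: trimethylaluminium, C[Al](C)C
Why: Copper-catalysed asymmetric conjugate addition should deliver methyl to the Si face of C3 under ligand control (3S), and the enolate, activated as its lithium aluminate, should be benzylated anti to that methyl (tandem conjugate addition–enolate alkylation), which sets the quaternary carbon (2R) with the two methyls cis.

Step 2
Reactants: 4 ketone
Product: 5 (5S,6R)-6-[(2,5-dimethoxyphenyl)methyl]-5,6-dimethylcyclohex-1-en-1-yl trifluoromethanesulfonate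
Conditions: KN(SiMe3)2, THF, −78 °C; PhNTf2, −78 → 0 °C
Reagents that add atoms: N-phenylbis(trifluoromethanesulfonimide), O=S(=O)(N(c1ccccc1)S(=O)(=O)C(F)(F)F)C(F)(F)F
Why: Only C6 of the ketone carries α-hydrogens, so enolate formation and O-triflation (enol triflate formation) are regiospecific and no stereocentre is touched.

Step 3
Reactants: 5 enol triflate
Product: 6 2-{[(1R,6S)-2-ethenyl-1,6-dimethylcyclohex-2-en-1-yl]methyl}-1,4-dimethoxybenzene
Conditions: CH2=CHSnBu3, Pd(PPh3)4 (5 mol%), LiCl, THF, 65 °C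
Reagents that add atoms: tributyl(vinyl)stannane, C=C[Sn](CCCC)(CCCC)CCCC
Why: Stille coupling of a hindered alkenyl triflate in the presence of chloride should give the 1-vinylcyclohexene diene without affecting the two stereocentres.

Step 4
Reactants: 6 diene; 7 methacrolein (2-methylprop-2-enal)
Product: 8 (1S,5R,6S)-5-[(2,5-dimethoxyphenyl)methyl]-1,5,6-trimethyl-1,2,3,5,6,7,8,8a-octahydronaphthalene-1-carbaldehyde (both C8a epimers)
Conditions: (S)-o-tolyl-oxazaborolidine from (S)-α,α-diphenylprolinol (20 mol%), Tf2NH (18 mol%), CH2Cl2, −78 → −40 °C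
Reagents that add atoms: none
Why: In this catalytic enantioselective Diels–Alder reaction the protonated oxazaborolidine binds s-trans methacrolein and should leave only the Re face of its C2 open, so the quaternary carbon C1 is set (S) by the catalyst whichever diene face reacts; the ortho rule and early bonding of the dienophile CH2 to the unhindered vinyl terminus give the regiochemistry, and the C8a centre formed alongside is erased in step 5.

Step 5
Reactants: 8 aldehyde
Product: 9 (1S,5R,6S)-5-[(2,5-dimethoxyphenyl)methyl]-1,5,6-trimethyl-1,2,3,4,5,6,7,8-octahydronaphthalene-1-carbaldehyde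
Conditions: TsOH·H2O (20 mol%), benzene, 60 °C
Reagents that add atoms: none
Why: Acid-catalysed olefin isomerisation: protonation at C4 gives the tertiary C4a cation, which should lose H-8a to give the more substituted ring-fusion olefin, so both C8a epimers converge; the aldehyde is not enolisable and C1, C5 and C6 are untouched.

Step 6
Reactants: 9 aldehyde
Product: 10 2-{[(1R,2S,5R)-5-ethenyl-1,2,5-trimethyl-1,2,3,4,5,6,7,8-octahydronaphthalen-1-yl]methyl}-1,4-dimethoxybenzene
Conditions: Ph3PCH3Br, KN(SiMe3)2, THF, 0 °C → rt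
Reagents that add atoms: methyltriphenylphosphonium bromide, C[P+](c1ccccc1)(c1ccccc1)c1ccccc1.[Br-]
Why: Wittig methylenation of a non-enolisable neopentyl aldehyde; no stereocentre is affected (the descriptor of the quaternary carbon changes only through CIP priorities).

Step 7
Reactants: 11 geraniol
Product: 12 [(2S,3S)-3-methyl-3-(4-methylpent-3-en-1-yl)oxiran-2-yl]methanol
Conditions: Ti(OiPr)4 (5 mol%), L-(+)-diethyl tartrate (6 mol%), t-BuOOH, 4 Å molecular sieves, CH2Cl2, −20 °C
Reagents that add atoms: tert-butyl hydroperoxide, CC(C)(C)OO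
Why: Sharpless asymmetric epoxidation: the allylic hydroxyl directs oxygen transfer to the 2,3-olefin only, and the L-(+)-tartrate should give the (2S,3S)-epoxide.

Step 8
Reactants: 12 epoxy alcohol
Product: 13 [(2S,3S)-3-methyl-3-(4-methylpent-3-en-1-yl)oxiran-2-yl]methyl 4-methylbenzenesulfonate
Conditions: TsCl, Et3N, DMAP (cat.), CH2Cl2, 0 °C
Reagents that add atoms: p-toluenesulfonyl chloride, Cc1ccc(S(=O)(=O)Cl)cc1
Why: Sulfonylation of the primary alcohol; the epoxide is untouched.

Step 9
Reactants: 13 epoxy tosylate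
Product: 15 (2S,3S)-3-(but-3-yn-1-yl)-2-methyl-2-(4-methylpent-3-en-1-yl)oxirane, via silylated epoxy alkyne 14 (not isolated)
Conditions: 1-(trimethylsilyl)propyne, n-BuLi, THF, −78 → 0 °C; 13, −78 → 0 °C; then K2CO3, MeOH, rt
Reagents that add atoms: 1-(trimethylsilyl)propyne, CC#C[Si](C)(C)C
Why: SN2 alkylation of the propargylic lithium reagent at the primary tosylate (the silyl group blocks the acetylenic end and disfavours allenyl products) should outrun attack at the trisubstituted epoxide, and methanolysis then removes the C-silyl group; both epoxide stereocentres are unchanged.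

Step 10
Reactants: 15 epoxy alkyne
Product: 16 (5S,6R)-6,10-dimethylundec-9-en-1-yne-5,6-diol
Conditions: HClO4 (cat.), THF/H2O, 0 °C → rt
Reagents that add atoms: water, O
Why: Acid-catalysed epoxide hydrolysis: water should open the protonated trisubstituted epoxide at the tertiary carbon with inversion, so the secondary carbinol keeps its configuration (S) and the tertiary carbinol becomes R.

Step 11
Reactants: 16 diol
Product: 17 (5S,6R)-5-{[tert-butyl(dimethyl)silyl]oxy}-6,10-dimethylundec-9-en-1-yn-6-ol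
Conditions: TBSOTf (1.1 equiv), 2,6-lutidine, CH2Cl2, −78 °C
Reagents that add atoms: tert-butyldimethylsilyl trifluoromethanesulfonate, CC(C)(C)[Si](C)(C)OS(=O)(=O)C(F)(F)F
Why: Silylation with a silyl triflate at low temperature should take the secondary hydroxyl and leave the tertiary one free.

Step 12
Reactants: 17 silyl ether
Product: 19 (1E,5S,6R)-5-{[tert-butyl(dimethyl)silyl]oxy}-1-iodo-2,6,10-trimethylundeca-1,9-dien-6-ol, via alkenylalane 18 (not isolated)
Conditions: Me3Al (4 equiv), Cp2ZrCl2 (0.5 equiv), CH2Cl2, 0 °C → rt; then I2, THF, −30 °C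
Reagents that add atoms: trimethylaluminium, C[Al](C)C; iodine, II
Why: Zirconium-catalysed carboalumination adds Me–Al syn across the terminal alkyne with methyl on the internal carbon, and iodinolysis with retention should give the (E)-alkenyl iodide; the tertiary hydroxyl travels as its aluminium alkoxide and the trisubstituted olefin is inert.

Step 13
Reactants: 10 vinyl octalin; 19 alkenyl iodide
Product: 21 2-{[(1R,2S,5R)-5-[(3E,7S,8R)-7-{[tert-butyl(dimethyl)silyl]oxy}-8-hydroxy-4,8,12-trimethyltrideca-3,11-dien-1-yl]-1,2,5-trimethyl-1,2,3,4,5,6,7,8-octahydronaphthalen-1-yl]methyl}-1,4-dimethoxybenzene, via B-alkyl-9-BBN borane 20 (not isolated)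
Conditions: 10, 9-BBN dimer, THF, rt → 50 °C; then aq. Cs2CO3, 19, Pd(dppf)Cl2 (10 mol%), AsPh3 (10 mol%), DMF, rt
Reagents that add atoms: none
Why: 9-BBN should add anti-Markovnikov to the vinyl group on the quaternary carbon, placing boron on the terminal carbon. The hydroxide-activated borate then transmetalates to the alkenylpalladium iodide formed from 19, and reductive elimination forms the C(sp3)–C(sp2) bond (hydroboration/B-alkyl Suzuki–Miyaura coupling). No ring is closed and no stereocentre is created; the E geometry of the alkenyl iodide is retained because oxidative addition and reductive elimination are stereoretentive. The step needs chemoselective hydroboration, which the substrate secures: the only other olefin of 10 is tetrasubstituted and flanked by two quaternary carbons, and 19 with its trisubstituted olefin is added only after the B–H is consumed. The bidentate phosphine with AsPh3 favours coupling over β-hydride elimination, and the free tertiary hydroxyl, silyl ether and aryl methyl ethers should be tolerated.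

Step 14
Reactants: 21 coupled dimethyl ether
Product: 22 2-{[(1R,2S,5R)-5-[(3E,7S,8R)-7-{[tert-butyl(dimethyl)silyl]oxy}-8-hydroxy-4,8,12-trimethyltrideca-3,11-dien-1-yl]-1,2,5-trimethyl-1,2,3,4,5,6,7,8-octahydronaphthalen-1-yl]methyl}benzene-1,4-diol
Conditions: NaSEt, DMF, 130 °C, argon
Reagents that add atoms: none
Why: Nucleophilic (SN2) demethylation of both aryl methyl ethers by thiolate; olefins, the alkyl silyl ether and the tertiary alcohol should be inert to this soft nucleophile.

Step 15
Reactants: 22 hydroquinone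
Product: 23 2-{[(1R,2S,5R)-5-[(3E,7S,8R)-7-{[tert-butyl(dimethyl)silyl]oxy}-8-hydroxy-4,8,12-trimethyltrideca-3,11-dien-1-yl]-1,2,5-trimethyl-1,2,3,4,5,6,7,8-octahydronaphthalen-1-yl]methyl}-1,4-phenylene bis(hydrogen sulfate)
Conditions: SO3·pyridine, pyridine, 0 °C → rt; aq. NaHCO3
Reagents that add atoms: sulfur trioxide–pyridine complex, O=S(=O)([O-])[n+]1ccccc1
Why: O-Sulfation of the two phenols with the sulfur trioxide–pyridine complex; the secondary hydroxyl is silylated and the hindered tertiary hydroxyl should not react under these conditions.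

Step 16
Reactants: 23 silylated bis-sulfate
Product: 24 2-{[(1R,2S,5R)-5-[(3E,7S,8R)-7,8-dihydroxy-4,8,12-trimethyltrideca-3,11-dien-1-yl]-1,2,5-trimethyl-1,2,3,4,5,6,7,8-octahydronaphthalen-1-yl]methyl}-1,4-phenylene bis(hydrogen sulfate) (CNP0442769.2)
Conditions: Bu4NF, THF, rt; then acidic ion-exchange resin, MeOH/H2O, 0 °C
Reagents that add atoms: none
Why: Fluoride-induced cleavage of the silyl ether; aryl sulfate monoesters are stable to fluoride and base, so the two sulfates should survive.

Compound list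
1 | 2-methylcyclohex-2-en-1-one | CC1=CCCCC1=O | starting material
2 | 2-(bromomethyl)-1,4-dimethoxybenzene | COc1ccc(OC)c(CBr)c1 | starting material
3 | dimethyl{[(3S)-2,3-dimethylcyclohex-1-en-1-yl]oxy}alumane | C[Al](C)OC1=C(C)[C@@H](C)CCC1 | intermediate (not isolated)
4 | (2R,3S)-2-[(2,5-dimethoxyphenyl)methyl]-2,3-dimethylcyclohexan-1-one | O=C1CCC[C@H](C)[C@@]1(C)Cc1cc(OC)ccc1OC | intermediate
5 | (5S,6R)-6-[(2,5-dimethoxyphenyl)methyl]-5,6-dimethylcyclohex-1-en-1-yl trifluoromethanesulfonate | O=S(=O)(OC1=CCC[C@H](C)[C@@]1(C)Cc1cc(OC)ccc1OC)C(F)(F)F | intermediate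
6 | 2-{[(1R,6S)-2-ethenyl-1,6-dimethylcyclohex-2-en-1-yl]methyl}-1,4-dimethoxybenzene | C=CC1=CCC[C@H](C)[C@@]1(C)Cc1cc(OC)ccc1OC | intermediate
7 | methacrolein (2-methylprop-2-enal) | CC(=C)C=O | starting material
8 | (1S,5R,6S)-5-[(2,5-dimethoxyphenyl)methyl]-1,5,6-trimethyl-1,2,3,5,6,7,8,8a-octahydronaphthalene-1-carbaldehyde (C8a epimers) | O=C[C@@]1(C)CCC=C2C1CC[C@H](C)[C@@]2(C)Cc1cc(OC)ccc1OC | intermediate
9 | (1S,5R,6S)-5-[(2,5-dimethoxyphenyl)methyl]-1,5,6-trimethyl-1,2,3,4,5,6,7,8-octahydronaphthalene-1-carbaldehyde | O=C[C@@]1(C)CCCC2=C1CC[C@H](C)[C@@]2(C)Cc1cc(OC)ccc1OC | intermediate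
10 | 2-{[(1R,2S,5R)-5-ethenyl-1,2,5-trimethyl-1,2,3,4,5,6,7,8-octahydronaphthalen-1-yl]methyl}-1,4-dimethoxybenzene | C=C[C@@]1(C)CCCC2=C1CC[C@H](C)[C@@]2(C)Cc1cc(OC)ccc1OC | intermediate
11 | geraniol, (2E)-3,7-dimethylocta-2,6-dien-1-ol | CC(C)=CCC/C(C)=C/CO | starting material
12 | [(2S,3S)-3-methyl-3-(4-methylpent-3-en-1-yl)oxiran-2-yl]methanol | CC(C)=CCC[C@]1(C)O[C@H]1CO | intermediate
13 | [(2S,3S)-3-methyl-3-(4-methylpent-3-en-1-yl)oxiran-2-yl]methyl 4-methylbenzenesulfonate | CC(C)=CCC[C@]1(C)O[C@H]1COS(=O)(=O)c1ccc(C)cc1 | intermediate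
14 | trimethyl{4-[(2S,3S)-3-methyl-3-(4-methylpent-3-en-1-yl)oxiran-2-yl]but-1-yn-1-yl}silane | CC(C)=CCC[C@]1(C)O[C@H]1CCC#C[Si](C)(C)C | intermediate (not isolated)
15 | (2S,3S)-3-(but-3-yn-1-yl)-2-methyl-2-(4-methylpent-3-en-1-yl)oxirane | CC(C)=CCC[C@]1(C)O[C@H]1CCC#C | intermediate
16 | (5S,6R)-6,10-dimethylundec-9-en-1-yne-5,6-diol | CC(C)=CCC[C@@](C)(O)[C@@H](O)CCC#C | intermediate
17 | (5S,6R)-5-{[tert-butyl(dimethyl)silyl]oxy}-6,10-dimethylundec-9-en-1-yn-6-ol | CC(C)=CCC[C@@](C)(O)[C@@H](O[Si](C)(C)C(C)(C)C)CCC#C | intermediate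
18 | (E)-alkenyl(dimethyl)alane of 17, tertiary oxygen as its dimethylaluminium alkoxide | CC(C)=CCC[C@@](C)(O[Al](C)C)[C@@H](O[Si](C)(C)C(C)(C)C)CC/C(C)=C/[Al](C)C | intermediate (not isolated)
19 | (1E,5S,6R)-5-{[tert-butyl(dimethyl)silyl]oxy}-1-iodo-2,6,10-trimethylundeca-1,9-dien-6-ol | CC(C)=CCC[C@@](C)(O)[C@@H](O[Si](C)(C)C(C)(C)C)CC/C(C)=C/I | intermediate
20 | 2-{[(1R,2S,5S)-5-[2-(9-borabicyclo[3.3.1]nonan-9-yl)ethyl]-1,2,5-trimethyl-1,2,3,4,5,6,7,8-octahydronaphthalen-1-yl]methyl}-1,4-dimethoxybenzene (5S by CIP priority only, same spatial arrangement as in 10) | C1CC2CCCC(C1)B2CC[C@@]3(C)CCCC4=C3CC[C@H](C)[C@@]4(C)Cc5cc(OC)ccc5OC | intermediate (not isolated)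
21 | 2-{[(1R,2S,5R)-5-[(3E,7S,8R)-7-{[tert-butyl(dimethyl)silyl]oxy}-8-hydroxy-4,8,12-trimethyltrideca-3,11-dien-1-yl]-1,2,5-trimethyl-1,2,3,4,5,6,7,8-octahydronaphthalen-1-yl]methyl}-1,4-dimethoxybenzene | CC(C)=CCC[C@@](C)(O)[C@@H](O[Si](C)(C)C(C)(C)C)CC/C(C)=C/CC[C@@]1(C)CCCC2=C1CC[C@H](C)[C@@]2(C)Cc1cc(OC)ccc1OC | intermediate
22 | hydroquinone of 21 (benzene-1,4-diol in place of 1,4-dimethoxybenzene) | CC(C)=CCC[C@@](C)(O)[C@@H](O[Si](C)(C)C(C)(C)C)CC/C(C)=C/CC[C@@]1(C)CCCC2=C1CC[C@H](C)[C@@]2(C)Cc1cc(O)ccc1O | intermediate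
23 | bis(hydrogen sulfate) of 22, secondary hydroxyl still silylated | CC(C)=CCC[C@@](C)(O)[C@@H](O[Si](C)(C)C(C)(C)C)CC/C(C)=C/CC[C@@]1(C)CCCC2=C1CC[C@H](C)[C@@]2(C)Cc1cc(OS(=O)(=O)O)ccc1OS(=O)(=O)O | intermediate
24 | 2-{[(1R,2S,5R)-5-[(3E,7S,8R)-7,8-dihydroxy-4,8,12-trimethyltrideca-3,11-dien-1-yl]-1,2,5-trimethyl-1,2,3,4,5,6,7,8-octahydronaphthalen-1-yl]methyl}-1,4-phenylene bis(hydrogen sulfate) | CC(C)=CCC[C@@](C)(O)[C@@H](O)CC/C(C)=C/CC[C@@]1(C)CCCC2=C1CC[C@H](C)[C@@]2(C)Cc1cc(OS(=O)(=O)O)ccc1OS(=O)(=O)O | target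

Total step count: 16.
Longest linear sequence: 10 steps (steps 1–6 then 13–16; the side-chain branch, steps 7–12 then 13–16, is equally long).

Steps most likely to fail

1. Step 4. The chiral catalyst and the hindered, chiral diene may be mismatched, which would slow the cycloaddition, erode facial selectivity at the new quaternary carbon, or let the diene oligomerise under acid. The fallback sets out from 6 and gives up catalyst control in favour of separation. Cycloaddition of 6 with methacrolein promoted by Me2AlCl (CH2Cl2, −78 °C) would give 8 together with the (1R)-epimer of aldehyde 8 F1. The mixture would be isomerised as in step 5 to 9 and the (1R)-epimer of aldehyde 9 F2. These are diastereomers, because C5 and C6 are already fixed, so they would be separated by chromatography. The fallback returns to the route at 9.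

2. Step 5. Olefin migration may stop at an equilibrium mixture, or the tertiary cation may be captured by the electron-rich arene or undergo a 1,2-shift. The fallback sets out from 8 and replaces the cationic isomerisation by a carbanionic one. Wittig methylenation of 8 (Ph3PCH3Br, KN(SiMe3)2, THF) would first give the 4a,5,6,7-hydro vinyl octalin F3. Equilibration of the ring olefin with potassium 3-aminopropylamide in 3-aminopropylamine at rt (base-mediated allylic isomerisation; the vinyl group on the quaternary carbon cannot migrate) would then give 10. The fallback returns to the route at 10.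

3. Step 10. Water may open the epoxide partly at the secondary carbon, which erodes the enantiomeric purity, or through a free tertiary cation, which gives the diastereomeric diol. The fallback sets out from 11 and builds the same diol by inversion at the secondary carbon under basic conditions. Sharpless epoxidation with D-(−)-diethyl tartrate would give the (2R,3R)-epoxy alcohol F4. Payne rearrangement with in situ thiolate opening (PhSH, NaOH, t-BuOH/H2O, 70 °C) would give the phenylsulfanyl diol F5 by clean SN2 inversion at C2. S-Methylation (Me3OBF4, CH2Cl2) to the sulfonium tetrafluoroborate F6 and closure with NaH in THF would give the terminal epoxy alcohol F7. Opening of F7 at its CH2 with allenylmagnesium bromide (Et2O, −20 °C) would give 16. The fallback returns to the route at 16.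

Further compounds
F1 | step 4 | (1R,5R,6S)-5-[(2,5-dimethoxyphenyl)methyl]-1,5,6-trimethyl-1,2,3,5,6,7,8,8a-octahydronaphthalene-1-carbaldehyde | O=C[C@]1(C)CCC=C2C1CC[C@H](C)[C@@]2(C)Cc1cc(OC)ccc1OC
F2 | step 4 | (1R,5R,6S)-5-[(2,5-dimethoxyphenyl)methyl]-1,5,6-trimethyl-1,2,3,4,5,6,7,8-octahydronaphthalene-1-carbaldehyde | O=C[C@]1(C)CCCC2=C1CC[C@H](C)[C@@]2(C)Cc1cc(OC)ccc1OC
F3 | step 5 | 2-{[(1R,2S,5R)-5-ethenyl-1,2,5-trimethyl-1,2,3,4,4a,5,6,7-octahydronaphthalen-1-yl]methyl}-1,4-dimethoxybenzene | C=C[C@@]1(C)CCC=C2C1CC[C@H](C)[C@@]2(C)Cc1cc(OC)ccc1OC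
F4 | step 10 | [(2R,3R)-3-methyl-3-(4-methylpent-3-en-1-yl)oxiran-2-yl]methanol | CC(C)=CCC[C@@]1(C)O[C@@H]1CO
F5 | step 10 | (2R,3R)-3,7-dimethyl-1-(phenylsulfanyl)oct-6-ene-2,3-diol | CC(C)=CCC[C@@](C)(O)[C@@H](O)CSc1ccccc1
F6 | step 10 | [(2R,3R)-2,3-dihydroxy-3,7-dimethyloct-6-en-1-yl](methyl)phenylsulfonium tetrafluoroborate | CC(C)=CCC[C@@](C)(O)[C@@H](O)C[S+](C)c1ccccc1.F[B-](F)(F)F
F7 | step 10 | (2R)-6-methyl-2-[(2S)-oxiran-2-yl]hept-5-en-2-ol | CC(C)=CCC[C@@](C)(O)[C@@H]1CO1
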